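**Plan**

- Retrosynthesis: the C–OOH bond is traced to an allylic C–Cl bond of opposite configuration. The cyclohexene is then contracted to a cyclopentene by removing the methyl-bearing olefin carbon (2-methylallyl chloride ⇐ 1-chloro-1-methylcyclopropane ⇐ cyclopentene + chloro(methyl)carbenoid). Last, the CH2–C(sp2) bond of the two-carbon tether is cut into an oxepane half and a hydrindene half.
- Enabling feature: the three contiguous ring atoms CH(OOH)–C(CH3)=C(alkyl) of the cyclohexene form a 2-methylallyl unit with a heteroatom at one end, the signature of a halocyclopropane ring opening on a cyclopentene.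
- Oxepane half: farnesol → tert-butyl carbonate → double Shi epoxidation → one Lewis-acid cascade that closes the oxepane, the cyclohexane and a temporary cyclic carbonate (which delivers the tertiary oxygen) → reduction, silylation, oxidation, methylenation to a vinyl group.
- Hydrindene half: a CBS-set carbinol on a cyclopentene directs a hydrogen-atom-transfer radical cyclization that builds the gem-dimethylcyclohexanone cis-fused; the carbinol is later oxidized away (traceless relay) to the ketone and its enol triflate.
- Union by B-alkyl Suzuki coupling, then ring expansion, displacement of chloride by hydrogen peroxide with inversion, and desilylation.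
- Stereochemistry: five centres of the oxepane half come from the two Shi epoxides and the E-olefin geometry; the hydrindane centres are relayed from the CBS carbinol; the C–OOH centre comes from convex-face carbenoid addition, suprafacial chloride shift and SN2 inversion.

Key step: step 19

Assumption: in the cis-fused bicyclic allyl system the bond to the gem-dimethyl carbon lies pseudoaxial on the cyclohexene, so a leaving group or nucleophile at the allylic CH prefers the face of the ring-fusion hydrogens; the hydroperoxide, which sits on the opposite face, is therefore introduced by inversion.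

**Oxepane half**

Step 1
Reactants: 1 (2E,6E)-farnesol
Product: 2 tert-butyl (2E,6E)-farnesyl carbonate
Conditions: Boc2O, DMAP (cat.), CH2Cl2, 0 °C to rt
Reagents that add atoms: di-tert-butyl dicarbonate, CC(C)(C)OC(=O)OC(=O)OC(C)(C)C
Why: DMAP-catalysed carbonate formation on the primary allylic alcohol; the carbonate deactivates the neighbouring olefin toward epoxidation and later serves as the internal oxygen nucleophile.

Step 2
Reactants: 2 tert-butyl (2E,6E)-farnesyl carbonate
Product: 3 tert-butyl (2E,6S,7S,10S)-6,7:10,11-diepoxyfarnesyl carbonate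
Conditions: L-fructose-derived Shi ketone (30 mol%), Oxone, K2CO3, Bu4NHSO4, MeCN/dimethoxymethane/aq. borate buffer, 0 °C
Reagents that add atoms: potassium peroxymonosulfate (active part of Oxone), [K+].[O-]S(=O)(=O)OO
Why: Shi asymmetric epoxidation (chiral dioxirane, spiro transition state) should oxidise only the two electron-rich trisubstituted olefins remote from the allylic carbonate, and the enantiomeric ketone sets all three epoxide centres as S by reagent control.

Step 3
Reactants: 3 tert-butyl (2E,6S,7S,10S)-6,7:10,11-diepoxyfarnesyl carbonate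
Product: 4 tricyclic hydroxy carbonate (trans-fused oxepane–cyclohexane with a trans-fused six-membered cyclic carbonate across the CH2O arm and the tertiary oxygen; free secondary OH on the oxepane)
Conditions: BF3·OEt2, CH2Cl2, −78 to −40 °C; aq. NaHCO3
Reagents that add atoms: none
Why: Lewis-acid epoxide-opening/cation–olefin cascade: the internal epoxide oxygen attacks the tertiary carbon of the activated terminal epoxide (7-endo, oxepane), the E-olefin opens the resulting epoxonium ion with inversion through a chair (cyclohexane, angular methyl axial), and the carbonate carbonyl captures the tertiary cation anti (equatorial C–O) with loss of isobutene, so all five stereocentres follow from the epoxides and the olefin geometry.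

Step 4
Reactants: 4 tricyclic hydroxy carbonate
Product: 5 benzoxepane triol (CH2OH arm, secondary OH on the oxepane, tertiary OH on the cyclohexane)
Conditions: LiAlH4, THF, 0 °C to rt; Rochelle salt work-up
Reagents that add atoms: none
Why: hydride reduction of the cyclic carbonate should free the primary and the tertiary alcohol without touching any stereocentre.

Step 5
Reactants: 5 benzoxepane triol
Product: 6 tris(triethylsilyl) ether of 5
Conditions: TESOTf, 2,6-lutidine, CH2Cl2, −78 to 0 °C
Reagents that add atoms: triethylsilyl trifluoromethanesulfonate, CC[Si](CC)(CC)OS(=O)(=O)C(F)(F)F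
Why: silyl triflate with a hindered base silylates primary, secondary and hindered tertiary alcohols alike.

Step 6
Reactants: 6 tris(triethylsilyl) ether
Product: 7 benzoxepane aldehyde (secondary and tertiary OH as triethylsilyl ethers)
Conditions: (COCl)2, DMSO, CH2Cl2, −78 to −40 °C; then Et3N, −78 °C to rt
Reagents that add atoms: none
Why: Swern oxidation cleaves and oxidises a primary triethylsilyl ether selectively while secondary and tertiary silyl ethers stay, so the aldehyde forms with its β-oxygen already protected against retro-aldol cleavage.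

Step 7
Reactants: 7 benzoxepane aldehyde
Product: 8 vinyl benzoxepane (bis-triethylsilyl ether; oxepane half)
Conditions: Ph3PCH3Br, KHMDS, THF, −78 to 0 °C
Reagents that add atoms: methyltriphenylphosphonium bromide, C[P+](c1ccccc1)(c1ccccc1)c1ccccc1.[Br-]
Why: Wittig methylenation with a salt-free ylide at low temperature; the α-centre lies between two fully substituted carbons and should not epimerise under these conditions.

**Hydrindene half**

Step 8
Reactants: 9 methyl 3-oxocyclopent-1-ene-1-carboxylate
Product: 10 methyl (3S)-3-hydroxycyclopent-1-ene-1-carboxylate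
Conditions: (R)-2-methyl-CBS-oxazaborolidine (10 mol%), catecholborane, toluene, −78 °C
Reagents that add atoms: none
Why: CBS reduction (1,2-selective with catecholborane); the alkenyl flank acts as the large group, so the (R)-catalyst should give the S carbinol, the only centre of this half set by catalysis.

Step 9
Reactants: 10 methyl (3S)-3-hydroxycyclopent-1-ene-1-carboxylate
Product: 11 methyl (3S)-3-(tert-butyldimethylsilyloxy)cyclopent-1-ene-1-carboxylate
Conditions: TBSCl, imidazole, DMF, rt
Reagents that add atoms: tert-butyldimethylsilyl chloride, CC(C)(C)[Si](C)(C)Cl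
Why: standard silylation; the bulky silyl ether is the stereodirecting group for step 11.

Step 10
Reactants: 11 methyl (3S)-3-(tert-butyldimethylsilyloxy)cyclopent-1-ene-1-carboxylate
Product: 13 1-[(3S)-3-(tert-butyldimethylsilyloxy)cyclopent-1-en-1-yl]-4-methylpent-4-en-1-one, via Weinreb amide 12 (not isolated)
Conditions: MeNH(OMe)·HCl, i-PrMgCl, THF, −20 °C; then (3-methylbut-3-en-1-yl)magnesium bromide, −20 to 0 °C
Reagents that add atoms: (3-methylbut-3-en-1-yl)magnesium bromide, C=C(C)CC[Mg]Br
Why: one-pot Weinreb amide formation and Grignard acylation; the chelated tetrahedral intermediate should stop the addition at the ketone.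

Step 11
Reactants: 13 1-[(3S)-3-(tert-butyldimethylsilyloxy)cyclopent-1-en-1-yl]-4-methylpent-4-en-1-one
Product: 14 cis-fused 1-(tert-butyldimethylsilyloxy)-7,7-dimethylhexahydroindan-4-one (silyloxy group on the face of both ring-fusion hydrogens)
Conditions: Fe(acac)3 (30 mol%), PhSiH3, EtOH/ethylene glycol, 60 °C; then DBU (cat.), CH2Cl2, rt
Reagents that add atoms: none
Why: hydrogen-atom-transfer-initiated radical conjugate addition (reductive olefin coupling): Markovnikov H-atom transfer gives the tertiary radical, which closes 6-endo on the enone β-carbon anti to the neighbouring silyloxy group; protonation or equilibration α to the ketone should give the more stable cis ring fusion.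

Step 12
Reactants: 14 cis-fused silyloxy hydrindanone
Product: 15 cis-fused 1-(tert-butyldimethylsilyloxy)-7,7-dimethyl-4-methylenehexahydroindane
Conditions: Ph3PCH3Br, KOtBu, toluene, 90 °C
Reagents that add atoms: methyltriphenylphosphonium bromide, C[P+](c1ccccc1)(c1ccccc1)c1ccccc1.[Br-]
Why: Wittig methylenation of a hindered ketone; the α-centre is already the thermodynamic cis-fused one.

Step 13
Reactants: 15 exocyclic olefin
Product: 16 cis-fused 1-(tert-butyldimethylsilyloxy)-4,7,7-trimethylhexahydroindan-4-ol (OH cis to the adjacent ring-fusion hydrogen)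
Conditions: Mn(dpm)3 (10 mol%), PhSiH3, O2 (1 atm), i-PrOH/CH2Cl2, 0 °C to rt; then P(OEt)3
Reagents that add atoms: dioxygen, O=O
Why: Mukaiyama hydration (Markovnikov H-atom transfer, O2 capture); the tertiary radical should be trapped on the convex, equatorial face because the axial approach is blocked by the syn-axial cyclopentane carbon, which places OH cis to the neighbouring ring-fusion hydrogen.

Step 14
Reactants: 16 silyloxy tertiary alcohol
Product: 17 cis-fused 4,7,7-trimethylhexahydroindane-1,4-diol
Conditions: TBAF, THF, rt
Reagents that add atoms: none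
Why: fluoride cleavage of the secondary silyl ether.

Step 15
Reactants: 17 diol
Product: 18 cis-fused 4-hydroxy-4,7,7-trimethylhexahydroindan-1-one
Conditions: Dess–Martin periodinane, CH2Cl2, rt
Reagents that add atoms: none
Why: Dess–Martin oxidation of the secondary alcohol only; this removes the relay stereocentre after it has served.

Step 16
Reactants: 18 hydroxy ketone
Product: 19 cis-fused 4-(triethylsilyloxy)-4,7,7-trimethylhexahydroindan-1-one
Conditions: TESOTf, 2,6-lutidine, CH2Cl2, −78 °C
Reagents that add atoms: triethylsilyl trifluoromethanesulfonate, CC[Si](CC)(CC)OS(=O)(=O)C(F)(F)F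
Why: low-temperature silylation of the tertiary alcohol; the ketone is not enolised by 2,6-lutidine at this temperature.

Step 17
Reactants: 19 silyloxy hydrindanone
Product: 20 enol triflate (cis-fused 3a,4,5,6,7,7a-hexahydro-1H-inden-3-yl triflate with the silyloxy, methyl and gem-dimethyl groups; hydrindene half)
Conditions: KHMDS, THF, −78 °C; then PhNTf2, −78 to 0 °C
Reagents that add atoms: N-phenylbis(trifluoromethanesulfonimide), O=S(=O)(N(c1ccccc1)S(=O)(=O)C(F)(F)F)C(F)(F)F
Why: kinetic deprotonation at the CH2 flank (the ring-fusion methine next to the gem-dimethyl carbon is too hindered) and O-triflation, so the ring-fusion centre is not touched.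

**Union and end game**

Step 18
Reactants: 8 vinyl benzoxepane; 20 enol triflate
Product: 22 coupled cyclopentene (tris-triethylsilyl ether), via B-alkyl-9-BBN borane 21 (not isolated)
Conditions: 9-BBN, THF, rt to 50 °C; then 20, Pd(dppf)Cl2 (5 mol%), AsPh3, Cs2CO3, DMF/H2O, rt to 45 °C
Reagents that add atoms: none
Why: B-alkyl Suzuki–Miyaura coupling: anti-Markovnikov hydroboration of the vinyl group, oxidative addition of zerovalent palladium to the enol triflate, base-assisted transmetalation and reductive elimination join the two halves at the CH2–C(sp2) bond.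

Step 19
Reactants: 22 coupled cyclopentene
Product: 24 ring-expanded allylic chloride (2-methylcyclohex-2-enyl chloride; chlorine on the face of the ring-fusion hydrogens), via chloro(methyl)cyclopropane 23 (not isolated)
Conditions: CH3CHCl2 (excess), n-BuLi (slow addition), Et2O, −40 °C; then warm to rt, toluene, 40 °C
Reagents that add atoms: 1,1-dichloroethane, CC(Cl)Cl
Why: α-elimination of lithiated 1,1-dichloroethane gives a chloro(methyl)carbenoid that adds to the trisubstituted cyclopentene in a concerted [2+1] closure of the three-membered ring; on warming the endo C–Cl bond ionises while the shared cyclopropane bond opens in a disrotatory two-electron electrocyclic ring opening, so the five-membered ring becomes the six-membered 2-methylallyl cation and chloride returns to its secondary end. The closest known reactions are the halocarbene ring expansion of cyclopentenes to 3-halocyclohexenes and the preparation of 1-chloro-1-methylcyclopropanes from 1,1-dichloroethane and butyllithium. Because the carbenoid carbon ends up between the two former olefin carbons, the ring size, the vinylic methyl group and the tetrasubstituted double bond arise together. The new C–Cl stereocentre is set by suprafacial chloride migration within the ion pair on the face from which the carbenoid added, the convex face of the ring-fusion hydrogens, since the gem-dimethyl carbon and the cyclohexane ring block the other face; this pseudoaxial chloride should also be the thermodynamic one. The step needs the chlorine endo (only that adduct can open to a cis-cyclohexenyl cation), which the syn-chloro preference of lithium chlorocarbenoids and the larger methyl group seeking the exo position should secure, and it needs chloride return to the secondary end, which the congestion at the chain-bearing end and the stability of the tetrasubstituted olefin should secure.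

Step 20
Reactants: 24 ring-expanded allylic chloride
Product: 25 tris-triethylsilyl ether of the target
Conditions: H2O2 (50% aq., large excess), CsOH·H2O, DMF, −20 to 0 °C
Reagents that add atoms: hydrogen peroxide, OO
Why: SN2 displacement of the pseudoaxial allylic chloride by hydroperoxide anion (α-effect nucleophile, as in the preparation of alkyl hydroperoxides from halides or sulfonates with basic hydrogen peroxide) inverts the centre and places OOH on the face opposite the ring-fusion hydrogens; the silyl ether on the nearby tertiary oxygen prevents intramolecular ether formation.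

Step 21
Reactants: 25 tris-triethylsilyl ether of the target
Product: 26 target
Conditions: HF·pyridine, pyridine/THF, 0 °C to rt
Reagents that add atoms: none
Why: buffered fluoride desilylation should remove the secondary and both tertiary silyl ethers without acid-induced cleavage of the allylic hydroperoxide.

**Compound list**

1 | (2E,6E)-farnesol | CC(C)=CCC/C(C)=C/CC/C(C)=C/CO | starting material
2 | tert-butyl (2E,6E)-farnesyl carbonate | CC(C)=CCC/C(C)=C/CC/C(C)=C/COC(=O)OC(C)(C)C | intermediate
3 | tert-butyl (2E,6S,7S,10S)-6,7:10,11-diepoxyfarnesyl carbonate | CC1(C)O[C@H]1CC[C@]1(C)O[C@H]1CC/C(C)=C/COC(=O)OC(C)(C)C | intermediate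
4 | tricyclic hydroxy carbonate (oxepane–cyclohexane–cyclic carbonate, all ring fusions trans) | O=C1OC[C@H]2[C@]3(C)CC[C@H](O)C(C)(C)O[C@H]3CC[C@]2(C)O1 | intermediate
5 | benzoxepane triol | OC[C@H]1[C@]2(C)CC[C@H](O)C(C)(C)O[C@H]2CC[C@]1(C)O | intermediate
6 | tris(triethylsilyl) ether of 5 | CC[Si](CC)(CC)OC[C@H]1[C@]2(C)CC[C@H](O[Si](CC)(CC)CC)C(C)(C)O[C@H]2CC[C@]1(C)O[Si](CC)(CC)CC | intermediate
7 | benzoxepane aldehyde (bis-triethylsilyl ether) | O=C[C@H]1[C@]2(C)CC[C@H](O[Si](CC)(CC)CC)C(C)(C)O[C@H]2CC[C@]1(C)O[Si](CC)(CC)CC | intermediate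
8 | vinyl benzoxepane (bis-triethylsilyl ether) | C=C[C@H]1[C@]2(C)CC[C@H](O[Si](CC)(CC)CC)C(C)(C)O[C@H]2CC[C@]1(C)O[Si](CC)(CC)CC | intermediate
9 | methyl 3-oxocyclopent-1-ene-1-carboxylate | COC(=O)C1=CC(=O)CC1 | starting material
10 | methyl (3S)-3-hydroxycyclopent-1-ene-1-carboxylate | COC(=O)C1=C[C@@H](O)CC1 | intermediate
11 | methyl (3S)-3-(tert-butyldimethylsilyloxy)cyclopent-1-ene-1-carboxylate | COC(=O)C1=C[C@@H](O[Si](C)(C)C(C)(C)C)CC1 | intermediate
12 | (3S)-3-(tert-butyldimethylsilyloxy)-N-methoxy-N-methylcyclopent-1-ene-1-carboxamide (not isolated) | CON(C)C(=O)C1=C[C@@H](O[Si](C)(C)C(C)(C)C)CC1 | intermediate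
13 | 1-[(3S)-3-(tert-butyldimethylsilyloxy)cyclopent-1-en-1-yl]-4-methylpent-4-en-1-one | C=C(C)CCC(=O)C1=C[C@@H](O[Si](C)(C)C(C)(C)C)CC1 | intermediate
14 | cis-fused 1-(tert-butyldimethylsilyloxy)-7,7-dimethylhexahydroindan-4-one | CC(C)(C)[Si](C)(C)O[C@@H]1[C@@H]2[C@H](CC1)C(=O)CCC2(C)C | intermediate
15 | cis-fused 1-(tert-butyldimethylsilyloxy)-7,7-dimethyl-4-methylenehexahydroindane | CC(C)(C)[Si](C)(C)O[C@@H]1[C@@H]2[C@H](CC1)C(=C)CCC2(C)C | intermediate
16 | cis-fused 1-(tert-butyldimethylsilyloxy)-4,7,7-trimethylhexahydroindan-4-ol | CC(C)(C)[Si](C)(C)O[C@@H]1[C@@H]2[C@H](CC1)[C@@](C)(O)CCC2(C)C | intermediate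
17 | cis-fused 4,7,7-trimethylhexahydroindane-1,4-diol | O[C@@H]1[C@@H]2[C@H](CC1)[C@@](C)(O)CCC2(C)C | intermediate
18 | cis-fused 4-hydroxy-4,7,7-trimethylhexahydroindan-1-one | O=C1[C@@H]2[C@H](CC1)[C@@](C)(O)CCC2(C)C | intermediate
19 | cis-fused 4-(triethylsilyloxy)-4,7,7-trimethylhexahydroindan-1-one | O=C1[C@@H]2[C@H](CC1)[C@@](C)(O[Si](CC)(CC)CC)CCC2(C)C | intermediate
20 | enol triflate of 19 (double bond toward the CH2 flank) | C1=C(OS(=O)(=O)C(F)(F)F)[C@@H]2[C@H](C1)[C@@](C)(O[Si](CC)(CC)CC)CCC2(C)C | intermediate
21 | B-alkyl-9-BBN borane from 8 (not isolated) | B1(CC[C@H]2[C@]3(C)CC[C@H](O[Si](CC)(CC)CC)C(C)(C)O[C@H]3CC[C@]2(C)O[Si](CC)(CC)CC)C2CCCC1CCC2 | intermediate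
22 | coupled cyclopentene (tris-triethylsilyl ether) | C1=C(CC[C@H]2[C@]3(C)CC[C@H](O[Si](CC)(CC)CC)C(C)(C)O[C@H]3CC[C@]2(C)O[Si](CC)(CC)CC)[C@@H]2[C@H](C1)[C@@](C)(O[Si](CC)(CC)CC)CCC2(C)C | intermediate
23 | endo-chloro-exo-methyl cyclopropane on the convex face of 22 (not isolated) | C[C@]1(Cl)[C@H]2C[C@H]3[C@@H]([C@@]12CC[C@H]1[C@]2(C)CC[C@H](O[Si](CC)(CC)CC)C(C)(C)O[C@H]2CC[C@]1(C)O[Si](CC)(CC)CC)C(C)(C)CC[C@]3(C)O[Si](CC)(CC)CC | intermediate
24 | ring-expanded allylic chloride | CC1=C(CC[C@H]2[C@]3(C)CC[C@H](O[Si](CC)(CC)CC)C(C)(C)O[C@H]3CC[C@]2(C)O[Si](CC)(CC)CC)[C@@H]2[C@H](C[C@@H]1Cl)[C@@](C)(O[Si](CC)(CC)CC)CCC2(C)C | intermediate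
25 | tris-triethylsilyl ether of the target | CC1=C(CC[C@H]2[C@]3(C)CC[C@H](O[Si](CC)(CC)CC)C(C)(C)O[C@H]3CC[C@]2(C)O[Si](CC)(CC)CC)[C@@H]2[C@H](C[C@H]1OO)[C@@](C)(O[Si](CC)(CC)CC)CCC2(C)C | intermediate
26 | target | CC1=C(CC[C@H]2[C@]3(C)CC[C@H](O)C(C)(C)O[C@H]3CC[C@]2(C)O)[C@@H]2[C@H](C[C@H]1OO)[C@@](C)(O)CCC2(C)C | target

**Step count and risks**

Total step count: 21. Longest linear sequence: 14 (steps 8–17, then 18–21).

Steps most likely to fail:

Step 19. The carbenoid may add with the chlorine exo (an adduct that cannot open to a cis-cyclohexenyl cation), or may add sluggishly to the hindered olefin. The fallback runs the ring expansion with dibromocarbene, where an endo halogen is always present, and brings in the methyl group afterwards. Setting out from 22, CHBr3/KOtBu (pentane, −20 °C) should give the gem-dibromocyclopropane F1. AgClO4 with 2,6-lutidine in aqueous acetone should open it to the ring-expanded 2-bromocyclohex-2-enol F2, with water captured on the face of the ring-fusion hydrogens. Suzuki–Miyaura methylation (trimethylboroxine, Pd(dppf)Cl2, K2CO3, dioxane, 80 °C) should give the 2-methyl allylic alcohol F3. MsCl/Et3N at −40 °C should give the allylic mesylate F4, which is displaced with H2O2/CsOH as in step 20, coming back to the route at 25.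

Step 20. Ionisation of the allylic chloride may outrun bimolecular displacement (capture with retention, or proton loss to a diene), and hydrogen peroxide may be alkylated twice. The fallback brings in the O–O unit as a protected monoalkyl peroxide. Setting out from 24, 2-methoxyprop-2-yl hydroperoxide with CsOH in dry DMF at −20 °C should give the peroxyketal F5 by SN2 displacement. Dilute acetic acid in aqueous THF should then release the hydroperoxide, coming back to the route at 25.

Step 3. The cascade may stop after the first ring closure, or may end by proton loss instead of carbonate capture. The fallback installs the tertiary alcohol after the cascade instead of within it. Setting out from 1, Ac2O/pyridine should give farnesyl acetate F6, and Shi epoxidation as in step 2 should give the diepoxy acetate F7. Me3SiOTf with 2,6-di-tert-butyl-4-methylpyridine at −78 °C, followed by mild acidic work-up, should give the bicyclic exocyclic olefin F8 by termination through proton loss. mCPBA/NaHCO3 should epoxidise the methylene group from the equatorial face to give the spiro-epoxide F9. LiAlH4 should open the epoxide at CH2 and cleave the acetate, coming back to the route at 5.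

**Further compounds**

F1 | step 19 | gem-dibromocyclopropane on the convex face of 22 | BrC1(Br)[C@H]2C[C@H]3[C@@H]([C@@]12CC[C@H]1[C@]2(C)CC[C@H](O[Si](CC)(CC)CC)C(C)(C)O[C@H]2CC[C@]1(C)O[Si](CC)(CC)CC)C(C)(C)CC[C@]3(C)O[Si](CC)(CC)CC
F2 | step 19 | ring-expanded 2-bromocyclohex-2-enol (OH on the face of the ring-fusion hydrogens) | BrC1=C(CC[C@H]2[C@]3(C)CC[C@H](O[Si](CC)(CC)CC)C(C)(C)O[C@H]3CC[C@]2(C)O[Si](CC)(CC)CC)[C@@H]2[C@H](C[C@@H]1O)[C@@](C)(O[Si](CC)(CC)CC)CCC2(C)C
F3 | step 19 | 2-methyl allylic alcohol (C–O epimer of the desilylated oxygen pattern of 25) | CC1=C(CC[C@H]2[C@]3(C)CC[C@H](O[Si](CC)(CC)CC)C(C)(C)O[C@H]3CC[C@]2(C)O[Si](CC)(CC)CC)[C@@H]2[C@H](C[C@@H]1O)[C@@](C)(O[Si](CC)(CC)CC)CCC2(C)C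
F4 | step 19 | allylic mesylate of F3 | CC1=C(CC[C@H]2[C@]3(C)CC[C@H](O[Si](CC)(CC)CC)C(C)(C)O[C@H]3CC[C@]2(C)O[Si](CC)(CC)CC)[C@@H]2[C@H](C[C@@H]1OS(C)(=O)=O)[C@@](C)(O[Si](CC)(CC)CC)CCC2(C)C
F5 | step 20 | 2-methoxyprop-2-yl peroxyketal of 25 | CC1=C(CC[C@H]2[C@]3(C)CC[C@H](O[Si](CC)(CC)CC)C(C)(C)O[C@H]3CC[C@]2(C)O[Si](CC)(CC)CC)[C@@H]2[C@H](C[C@H]1OOC(C)(C)OC)[C@@](C)(O[Si](CC)(CC)CC)CCC2(C)C
F6 | step 3 | (2E,6E)-farnesyl acetate | CC(C)=CCC/C(C)=C/CC/C(C)=C/COC(C)=O
F7 | step 3 | (2E,6S,7S,10S)-6,7:10,11-diepoxyfarnesyl acetate | CC1(C)O[C@H]1CC[C@]1(C)O[C@H]1CC/C(C)=C/COC(C)=O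
F8 | step 3 | bicyclic exocyclic olefin (trans-fused oxepane–methylenecyclohexane, acetoxymethyl arm, free secondary OH) | CC(=O)OC[C@H]1[C@]2(C)CC[C@H](O)C(C)(C)O[C@H]2CCC1=C
F9 | step 3 | spiro-epoxide of F8 (oxygen equatorial) | CC(=O)OC[C@H]1[C@]2(C)CC[C@H](O)C(C)(C)O[C@H]2CC[C@@]13CO3
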